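**Assumptions**
- The SMILES is taken literally: primary (E)-allylic sulfone, guanidine free base, ring = (1S,6R)-1,2,6-trimethylcyclohex-2-en-1-yl (vicinal methyls cis, side chain trans to the secondary methyl).
- Numbered compounds are building blocks, intermediates and the target. Simple reagents and catalysts are not numbered; those that donate atoms are given with SMILES in each step.

## Retrosynthetic overview
1. C–S bond last: allylic bromide 17 + zwitterionic sulfinate 20 (hypotaurocyamine), no protecting groups on nitrogen.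
2. C8–C7 bond and the 6E trisubstituted alkene: proposed new Cu–H/Ni syn-hydroalkylation of 2-alkyne 14 with primary iodide 8.
3. Alkyne 14 from geraniol (2E alkene inherited): terminal epoxide cleavage, then Corey–Fuchs/methylation.
4. Iodide 8 from 2-methylcyclohex-2-enone: Cu-catalysed asymmetric conjugate methylation (sets 6R), anti enolate alkylation (sets quaternary 1S), enol triflate → methyl coupling (ring alkene).
5. The only ring is purchased; no ring-forming step.

## Route

**Step 1**
Reactants: 1, 2-methylcyclohex-2-en-1-one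
Product: 2, (R)-[(2,3-dimethylcyclohex-1-en-1-yl)oxy]trimethylsilane
Conditions: Me3Al, CuTC (2 mol %), chiral phosphoramidite L* (4 mol %; the antipode that gives 3R), Et2O, −30 °C; then TMSOTf, THF, −30 → 0 °C
Reagents that add atoms: trimethylaluminium, C[Al](C)C; TMSOTf, C[Si](C)(C)OS(=O)(=O)C(F)(F)F
Why: Cu-catalysed asymmetric conjugate addition to an α-substituted enone sets the secondary methyl stereocentre (R) under ligand control, and O-silylation locks the tetrasubstituted enolate regiochemistry.

**Step 2**
Reactants: 2; 3, tert-butyl bromoacetate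
Product: 4, tert-butyl 2-[(1S,2R)-1,2-dimethyl-6-oxocyclohexyl]acetate
Conditions: MeLi, THF, 0 °C; then DMPU, 3, −78 → −20 °C
Reagents that add atoms: 3, BrCC(=O)OC(C)(C)C
Why: Regiospecific lithium enolate SN2 alkylation; the C3 methyl sits pseudoaxial (A1,2 strain) and the electrophile enters axially anti to it, giving the quaternary centre (S) with the acetate arm trans to that methyl (expected dr ≥ 8:1, separable).

**Step 3**
Reactants: 4
Product: 5, tert-butyl 2-[(1S,6R)-1,6-dimethyl-2-{[(trifluoromethyl)sulfonyl]oxy}cyclohex-2-en-1-yl]acetate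
Conditions: KHMDS, THF, −78 °C; PhNTf2, −78 → 0 °C
Reagents that add atoms: N-phenyl-bis(trifluoromethanesulfonimide), O=S(=O)(N(c1ccccc1)S(=O)(=O)C(F)(F)F)C(F)(F)F
Why: Kinetic enol triflate formation; the ketone can enolise only away from the quaternary carbon and is more acidic than the hindered tert-butyl ester.

**Step 4**
Reactants: 5
Product: 6, tert-butyl 2-[(1S,6R)-1,2,6-trimethylcyclohex-2-en-1-yl]acetate
Conditions: MeMgBr, Fe(acac)3 (5 mol %), THF/NMP, −30 °C
Reagents that add atoms: methylmagnesium bromide, C[Mg]Br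
Why: Fe-catalysed Kumada-type coupling of an alkenyl triflate installs the vinylic methyl and fixes the ring alkene position; the tert-butyl ester survives at low temperature.

**Step 5**
Reactants: 6
Product: 7, 2-[(1S,6R)-1,2,6-trimethylcyclohex-2-en-1-yl]ethan-1-ol
Conditions: LiAlH4, Et2O, 0 °C
Reagents that add atoms: none
Why: Standard hydride reduction of the ester to the primary alcohol; the alkene and stereocentres are untouched.

**Step 6**
Reactants: 7
Product: 8, (5R,6S)-6-(2-iodoethyl)-1,5,6-trimethylcyclohex-1-ene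
Conditions: I2, PPh3, imidazole, CH2Cl2, 0 °C → rt
Reagents that add atoms: iodine, II
Why: Appel-type (Garegg–Samuelsson) iodination of an unhindered primary alcohol.

**Step 7**
Reactants: 9, geraniol
Product: 10, geranyl TBDPS ether, (E)-tert-butyl[(3,7-dimethylocta-2,6-dien-1-yl)oxy]diphenylsilane
Conditions: TBDPSCl, imidazole, DMF, rt
Reagents that add atoms: TBDPSCl, CC(C)(C)[Si](Cl)(c1ccccc1)c1ccccc1
Why: Routine silylation; TBDPS tolerates the later acidic, organolithium and Cu–H steps.

**Step 8**
Reactants: 10
Product: 11, tert-butyl{[(2E)-5-(3,3-dimethyloxiran-2-yl)-3-methylpent-2-en-1-yl]oxy}diphenylsilane (racemic epoxide; this centre is destroyed in step 9)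
Conditions: mCPBA, NaHCO3, CH2Cl2, −20 °C
Reagents that add atoms: mCPBA, OOC(=O)c1cccc(Cl)c1
Why: Prilezhaev epoxidation, selective for the remote electron-rich 6,7-alkene because the 2,3-alkene is deactivated by the allylic oxygen.

**Step 9**
Reactants: 11
Product: 12, (E)-6-[(tert-butyldiphenylsilyl)oxy]-4-methylhex-4-enal
Conditions: H5IO6, THF/Et2O, 0 °C
Reagents that add atoms: none (the aldehyde oxygen is the former epoxide oxygen; acetone is lost)
Why: Periodic acid opens the epoxide and cleaves the resulting diol (Malaprade-type) to the aldehyde without touching the E-alkene.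

**Step 10**
Reactants: 12
Product: 13, (E)-tert-butyl[(7,7-dibromo-3-methylhepta-2,6-dien-1-yl)oxy]diphenylsilane
Conditions: CBr4, PPh3, CH2Cl2, 0 °C
Reagents that add atoms: carbon tetrabromide, BrC(Br)(Br)Br
Why: Corey–Fuchs (Ramirez) dibromo-olefination of an unhindered aldehyde.

**Step 11**
Reactants: 13
Product: 14, (E)-tert-butyl[(3-methyloct-2-en-6-yn-1-yl)oxy]diphenylsilane
Conditions: n-BuLi (2.2 equiv), THF, −78 °C; then MeI, −78 °C → rt
Reagents that add atoms: iodomethane, CI
Why: Second stage of the Corey–Fuchs sequence gives the lithium acetylide, which is C-methylated in the same pot to the methyl-capped alkyne.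

**Step 12 (proposed new step)**
Reactants: 8; 14
Product: 15, tert-butyl({(2E,6E)-3,7-dimethyl-9-[(1S,6R)-1,2,6-trimethylcyclohex-2-en-1-yl]nona-2,6-dien-1-yl}oxy)diphenylsilane
Conditions: IPr*CuCl (10 mol %), NiCl2·dme (5 mol %)/4,4′,4″-tri-tert-butylterpyridine (6 mol %), (EtO)2MeSiH, CsF, 1,4-dioxane/DME, 35 °C
Reagents that add atoms: none (the added H comes from the silane)
Why: Proposed new method: ligand-controlled Cu–H/Ni dual-catalytic syn-hydroalkylation of an unsymmetrical dialkyl 2-alkyne, in which the very bulky (NHC)Cu–H adds syn with Cu on the CH3-bearing alkyne carbon (the same steric bias seen in hydrozirconation and borylcupration of 2-alkynes), the configurationally stable alkenyl-copper transmetallates to (terpy)Ni, and Ni activates primary iodide 8 by halogen abstraction and forms the C(sp2)–C(sp3) bond with retention, so the C8–C7 bond and the 6E alkene are made together; the closest known reaction is Cu–H/Ni anti-Markovnikov hydroalkylation of terminal alkynes with alkyl iodides, which has not been shown to control regiochemistry on methyl/alkyl internal alkynes, and the trisubstituted alkenes, silyl ether and stereocentres should be inert to Cu–H.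

**Step 13**
Reactants: 15
Product: 16, (2E,6E)-3,7-dimethyl-9-[(1S,6R)-1,2,6-trimethylcyclohex-2-en-1-yl]nona-2,6-dien-1-ol
Conditions: TBAF, THF, 0 °C → rt
Reagents that add atoms: none
Why: Fluoride desilylation under non-acidic conditions leaves the triene intact.

**Step 14**
Reactants: 16
Product: 17, (5R,6S)-6-[(3E,7E)-9-bromo-3,7-dimethylnona-3,7-dien-1-yl]-1,5,6-trimethylcyclohex-1-ene
Conditions: MsCl, Et3N, THF, −40 °C; then LiBr, THF, 0 °C
Reagents that add atoms: lithium bromide, [Li+].[Br-]
Why: Mesylation followed by SN2 bromide displacement gives the primary allylic bromide without acid, preserving alkene geometry (as for farnesyl bromide).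

**Step 15**
Reactants: 18, hypotaurine (2-aminoethanesulfinic acid); 19, 1H-pyrazole-1-carboxamidine hydrochloride
Product: 20, hypotaurocyamine (2-guanidinoethanesulfinic acid, zwitterion)
Conditions: Na2CO3, H2O, rt; isolate the zwitterion at about pH 7
Reagents that add atoms: 19, Cl.NC(=N)n1cccn1
Why: Standard amine guanylation with a pyrazole carboxamidine; the sulfinate is a spectator and the product is a known zwitterion.

**Step 16**
Reactants: 17; 20
Product: 21, Agelasidine C
Conditions: Bu4NI (cat.), DMF, rt → 35 °C; then basic ion-exchange resin (OH form), MeOH, to liberate the free base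
Reagents that add atoms: 20, NC(N)=NCCS(=O)O
Why: Sulfinate S-alkylation (SN2) at the primary allylic bromide gives the E-allyl sulfone; the guanidinium is protonated in the zwitterion and therefore non-nucleophilic, so no N-protection or acidic deprotection is needed.

## Compound list
1 | 2-methylcyclohex-2-en-1-one | CC1=CCCCC1=O | starting material
2 | (R)-[(2,3-dimethylcyclohex-1-en-1-yl)oxy]trimethylsilane | C[C@@H]1CCCC(O[Si](C)(C)C)=C1C | intermediate
3 | tert-butyl bromoacetate | BrCC(=O)OC(C)(C)C | starting material
4 | tert-butyl 2-[(1S,2R)-1,2-dimethyl-6-oxocyclohexyl]acetate | O=C1CCC[C@@H](C)[C@]1(C)CC(=O)OC(C)(C)C | intermediate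
5 | tert-butyl 2-[(1S,6R)-1,6-dimethyl-2-(triflyloxy)cyclohex-2-en-1-yl]acetate | FC(F)(F)S(=O)(=O)OC1=CCC[C@@H](C)[C@]1(C)CC(=O)OC(C)(C)C | intermediate
6 | tert-butyl 2-[(1S,6R)-1,2,6-trimethylcyclohex-2-en-1-yl]acetate | CC1=CCC[C@@H](C)[C@]1(C)CC(=O)OC(C)(C)C | intermediate
7 | 2-[(1S,6R)-1,2,6-trimethylcyclohex-2-en-1-yl]ethan-1-ol | CC1=CCC[C@@H](C)[C@]1(C)CCO | intermediate
8 | (5R,6S)-6-(2-iodoethyl)-1,5,6-trimethylcyclohex-1-ene | CC1=CCC[C@@H](C)[C@]1(C)CCI | intermediate
9 | geraniol | CC(C)=CCC/C(C)=C/CO | starting material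
10 | geranyl TBDPS ether | CC(C)=CCC/C(C)=C/CO[Si](c1ccccc1)(c1ccccc1)C(C)(C)C | intermediate
11 | 6,7-epoxygeranyl TBDPS ether (racemic epoxide) | CC1(C)OC1CC/C(C)=C/CO[Si](c1ccccc1)(c1ccccc1)C(C)(C)C | intermediate
12 | (E)-6-[(tert-butyldiphenylsilyl)oxy]-4-methylhex-4-enal | O=CCC/C(C)=C/CO[Si](c1ccccc1)(c1ccccc1)C(C)(C)C | intermediate
13 | (E)-tert-butyl[(7,7-dibromo-3-methylhepta-2,6-dien-1-yl)oxy]diphenylsilane | BrC(Br)=CCC/C(C)=C/CO[Si](c1ccccc1)(c1ccccc1)C(C)(C)C | intermediate
14 | (E)-tert-butyl[(3-methyloct-2-en-6-yn-1-yl)oxy]diphenylsilane | CC#CCC/C(C)=C/CO[Si](c1ccccc1)(c1ccccc1)C(C)(C)C | intermediate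
15 | TBDPS ether of (2E,6E)-3,7-dimethyl-9-[(1S,6R)-1,2,6-trimethylcyclohex-2-en-1-yl]nona-2,6-dien-1-ol | CC1=CCC[C@@H](C)[C@]1(C)CC/C(C)=C/CC/C(C)=C/CO[Si](c1ccccc1)(c1ccccc1)C(C)(C)C | intermediate
16 | (2E,6E)-3,7-dimethyl-9-[(1S,6R)-1,2,6-trimethylcyclohex-2-en-1-yl]nona-2,6-dien-1-ol | CC1=CCC[C@@H](C)[C@]1(C)CC/C(C)=C/CC/C(C)=C/CO | intermediate
17 | (5R,6S)-6-[(3E,7E)-9-bromo-3,7-dimethylnona-3,7-dien-1-yl]-1,5,6-trimethylcyclohex-1-ene | CC1=CCC[C@@H](C)[C@]1(C)CC/C(C)=C/CC/C(C)=C/CBr | intermediate
18 | hypotaurine (2-aminoethanesulfinic acid) | NCCS(=O)O | starting material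
19 | 1H-pyrazole-1-carboxamidine hydrochloride | Cl.NC(=N)n1cccn1 | starting material
20 | hypotaurocyamine (2-guanidinoethanesulfinic acid, zwitterion) | NC(N)=NCCS(=O)O | intermediate
21 | Agelasidine C, 1-[2-({(2E,6E)-3,7-dimethyl-9-[(1S,6R)-1,2,6-trimethylcyclohex-2-en-1-yl]nona-2,6-dien-1-yl}sulfonyl)ethyl]guanidine | CC1=CCC[C@@H](C)[C@]1(C)CC/C(C)=C/CC/C(C)=C/CS(=O)(=O)CCN=C(N)N | target

## Summary
Total steps: 16.
Longest linear sequence: 10 (steps 1–6, 12, 13, 14, 16, from compound 1).

Three steps most likely to fail: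
1. **Step 12 (proposed new hydroalkylation).** Risks: the regioisomeric hydrocupration gives an inseparable constitutional isomer; Cu–H may reduce iodide 8; Ni–H may isomerise alkenes. Fallback (known chemistry): hydrozirconate 14 with excess Cp2Zr(H)Cl under equilibrating conditions and quench with I2 to give the (E)-2-iodoalkene. Then perform a B-alkyl Suzuki–Miyaura coupling with the borate from 8 (t-BuLi, B-MeO-9-BBN; Pd(dppf)Cl2, base).
2. **Step 2 (quaternary-centre alkylation).** Risks: proton transfer to the bromoacetate and insufficient dr. Fallback: allylate the enolate instead (allyl iodide, or Pd(0)/allyl acetate), the best-precedented electrophile for this enolate. Then shorten the arm by Lemieux–Johnson cleavage, Pinnick oxidation and esterification to rejoin the route at the ester stage.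
3. **Step 16 (S-alkylation with the unprotected zwitterion).** Risks: poor solubility of 20 and competing N-alkylation if any guanidine is deprotonated. Fallback: alkylate 17 with sodium 2-phthalimidoethanesulfinate (from 2-phthalimidoethanesulfonyl chloride and Na2SO3), remove the phthalimide with hydrazine, and guanylate the free amine with 19.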